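The butenolide ring (O1, C2, C3, C4, C5) is disconnected at O1–C5 and C2–C3, which excises its lactone unit O1–C2(=O) as carbon dioxide. The key step exploits that C3 is the α-carbon of an ethyl ketone (C4=O) and C5 a vinylic carbon: CO2 is captured by the C3 enolate and the new carboxylate is joined to C5 by copper-catalysed, stereoretentive displacement of iodide. The precursor is an acyclic (E)-2-iodo enone whose geometry (C7 cis to C4, set by syn-hydrostannation of an ynone) becomes that of the exocyclic C5=C6 bond, the geometry that anti-oxymetalation of the ynone would not deliver.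

Key step: step 9

Remark 1: the locants O1, C2 (lactone carbonyl), C3 (methyl-bearing), C4 (enol carbon), C5, C6 (exocyclic CH) and C7 (stereocentre) are used throughout for the butenolide and its side chain. The target is taken as drawn, with C7 cis to C4 across C5=C6 (5E) and C7 of S configuration.

Remark 2 (assumption): in step 3, Ru(OAc)2[(S)-BINAP] is assumed to hydrogenate the chelated alkene face that gives S, by extension of the face rule of the geraniol/nerol series. Should the sense prove opposite, the (R)-ligand is used instead.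

Step 1
Reactants: 1 3-bromofuran; 2 pent-4-ynal
Product: 4 1-(furan-3-yl)pent-4-yn-1-ol (racemic), via 3-furyllithium 3 (not isolated)
Conditions: n-BuLi, THF, −78 °C; then 2, −78 °C; aq NH4Cl
Reagents that add atoms: none
Why: Bromine–lithium exchange followed by 1,2-addition of the aryllithium to the aldehyde, which at −78 °C should outrun both isomerisation of 3-lithiofuran and deprotonation of the terminal alkyne; the carbinol centre is left racemic on purpose because step 5 oxidises it.

Step 2
Reactants: 5 geranyl acetate
Product: 6 (2E,6E)-8-hydroxy-3,7-dimethylocta-2,6-dien-1-yl acetate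
Conditions: SeO2 (0.1 equiv), t-BuOOH (3 equiv), salicylic acid (0.1 equiv), CH2Cl2, rt
Reagents that add atoms: tert-butyl hydroperoxide CC(C)(C)OO (oxygen, relayed by SeO2)
Why: Riley allylic oxidation (ene reaction, then [2,3]-sigmatropic shift) should functionalise the (E)-methyl group of the more electron-rich terminal alkene, the alkene next to the acetate being deactivated; no stereocentre is formed.

Step 3
Reactants: 6 (2E,6E)-8-hydroxy-3,7-dimethylocta-2,6-dien-1-yl acetate
Product: 7 (2E,7S)-8-hydroxy-3,7-dimethyloct-2-en-1-yl acetate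
Conditions: H2 (30 atm), Ru(OAc)2[(S)-BINAP] (1 mol %), MeOH, rt
Reagents that add atoms: none
Why: Hydroxyl-directed Noyori asymmetric hydrogenation of the 2-methylallylic alcohol, in which the alkoxide-chelated alkene is reduced on the face selected by the BINAP ligand and so sets the stereocentre (the later C7) as S by reagent control, while the alkene next to the acetate cannot chelate and should stay untouched.

Step 4
Reactants: 4 1-(furan-3-yl)pent-4-yn-1-ol; 7 (2E,7S)-8-hydroxy-3,7-dimethyloct-2-en-1-yl acetate
Product: 9 (2S,6E,9E)-13-(furan-3-yl)-2,6,10-trimethyltrideca-6,9-diene-1,13-diol (both C13 epimers), via alkenylalane 8 (not isolated)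
Conditions: Me3Al (5 equiv), Cp2ZrCl2 (0.25 equiv), CH2Cl2, 0 °C to rt; then 7, Pd(PPh3)4 (5 mol %), THF, rt; aq Rochelle salt
Reagents that add atoms: trimethylaluminium C[Al](C)C
Why: Negishi zirconium-catalysed carboalumination adds methyl and aluminium syn across the terminal alkyne (methyl to the internal carbon), and the alkenylalane is then allylated at the primary terminus of the π-allylpalladium formed from the acetate (Negishi alkenyl–allyl coupling), so both trisubstituted alkenes should come out E; the two hydroxyls travel as aluminium alkoxides and no stereocentre is formed.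

Step 5
Reactants: 9 (2S,6E,9E)-13-(furan-3-yl)-2,6,10-trimethyltrideca-6,9-diene-1,13-diol
Product: 10 (2S,6E,9E)-13-(furan-3-yl)-2,6,10-trimethyl-13-oxotrideca-6,9-dienal
Conditions: Dess–Martin periodinane (2.6 equiv), CH2Cl2, 0 °C to rt; aq Na2S2O3/NaHCO3 work-up
Reagents that add atoms: none
Why: Dess–Martin oxidation should convert the primary alcohol into the aldehyde and the furyl carbinol into the ketone in one operation, under non-basic conditions that do not epimerise the α-methyl aldehyde.

Step 6
Reactants: 10 (2S,6E,9E)-13-(furan-3-yl)-2,6,10-trimethyl-13-oxotrideca-6,9-dienal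
Product: 11 (4E,7E,12S)-1-(furan-3-yl)-4,8,12-trimethyltetradeca-4,7-dien-13-yn-1-one
Conditions: dimethyl (1-diazo-2-oxopropyl)phosphonate (1.3 equiv), K2CO3 (2 equiv), MeOH, 0 °C
Reagents that add atoms: Ohira–Bestmann reagent CC(=O)C(=[N+]=[N-])P(=O)(OC)OC
Why: Seyferth–Gilbert homologation in its Ohira–Bestmann form should convert the aldehyde, far more reactive than the aryl ketone, into the terminal alkyne by way of the alkylidene carbene and 1,2-hydride shift; the low temperature is chosen to keep the α-stereocentre (C7) intact.

Step 7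
Reactants: 11 (4E,7E,12S)-1-(furan-3-yl)-4,8,12-trimethyltetradeca-4,7-dien-13-yn-1-one
Product: 12 (4E,7E,12S)-1-(furan-3-yl)-4,8,12-trimethylheptadeca-4,7-dien-13-yne-1,15-dione
Conditions: propionyl chloride (1.2 equiv), PdCl2(PPh3)2 (2 mol %), CuI (4 mol %), Et3N (1.5 equiv), THF, rt
Reagents that add atoms: propionyl chloride CCC(=O)Cl
Why: Acyl Sonogashira coupling (copper acetylide transferred to the acylpalladium chloride) should give the ynone under mild amine conditions that tolerate the furyl ketone and leave the propargylic stereocentre alone.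

Step 8
Reactants: 12 (4E,7E,12S)-1-(furan-3-yl)-4,8,12-trimethylheptadeca-4,7-dien-13-yne-1,15-dione
Product: 14 (4E,7E,12S,13E)-1-(furan-3-yl)-14-iodo-4,8,12-trimethylheptadeca-4,7,13-triene-1,15-dione, via vinylstannane 13 (not isolated)
Conditions: Bu3SnH (1.1 equiv, slow addition), Pd(PPh3)4 (2 mol %), THF, 0 °C; then I2 (1.1 equiv), 0 °C, dark
Reagents that add atoms: iodine II
Why: Palladium-catalysed hydrostannation adds H and Sn syn across the ynone with tin on the carbon next to the carbonyl (C5), and iododestannylation proceeds with retention, so iodine should end cis to H6 and the C7 chain cis to the acyl carbon C4 (13E).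

Step 9
Reactants: 14 (4E,7E,12S,13E)-1-(furan-3-yl)-14-iodo-4,8,12-trimethylheptadeca-4,7,13-triene-1,15-dione
Product: 16 (5E)-5-[(2S,6E,9E)-13-(furan-3-yl)-2,6,10-trimethyl-13-oxotrideca-6,9-dien-1-ylidene]-4-hydroxy-3-methylfuran-2(5H)-one (target), via β-keto carboxylate 15 (not isolated)
Conditions: CO2 (1.0 MPa), DBU (3 equiv), CuI (10 mol %), 3,4,7,8-tetramethyl-1,10-phenanthroline (20 mol %), MeCN, 40 °C, dark; then 1 M HCl
Reagents that add atoms: carbon dioxide O=C=O
Why: Proposed new method: DBU and CO2 carboxylate the C3 enolate of the ethyl ketone reversibly to the β-keto carboxylate 15 (C2–C3), which binds monovalent copper, adds oxidatively across the adjacent vinylic C5–I bond through a six-membered cupracycle and closes the lactone by C–O reductive elimination from trivalent copper (O1–C5). The closest known reaction types are the silver-catalysed incorporation of CO2 into conjugated ynones to give tetronic acids and the CuI-catalysed intramolecular O-vinylation of carboxylic acids with vinyl halides (Ullmann type). The ring (O1, C2, C3, C4, C5) closes in a 5-exo sense at the trigonal carbon C5, the C5=C6 bond staying outside the ring. No stereocentre is formed (C3 ends as the enol carbon); the geometry of C5=C6 is controlled by retention at C5 in the coupling, so that the (13E)-iodide should give the ylidene with C7 cis to C4. The step needs the coupling to be faster than loss of CO2, than 6-endo oxa-Michael closure onto C6 and than E/Z equilibration or dehydroiodination of the iodide, which the easy oxidative addition of a 2-iodo enone, the CO2 pressure and the syn (not anti) arrangement of H6 and iodine should secure. C7 is shielded from γ-deprotonation because the planar dienolate would suffer A(1,3) strain with the cis acyl group, and carboxylation next to the furyl ketone is reversible and unproductive.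

Compound list
1 | 3-bromofuran | Brc1ccoc1 | starting material
2 | pent-4-ynal | O=CCCC#C | starting material
3 | 3-furyllithium | [Li]c1ccoc1 | intermediate
4 | 1-(furan-3-yl)pent-4-yn-1-ol (racemic) | OC(CCC#C)c1ccoc1 | intermediate
5 | geranyl acetate, (2E)-3,7-dimethylocta-2,6-dien-1-yl acetate | CC(C)=CCC/C(C)=C/COC(C)=O | starting material
6 | (2E,6E)-8-hydroxy-3,7-dimethylocta-2,6-dien-1-yl acetate | OC/C(C)=C/CC/C(C)=C/COC(C)=O | intermediate
7 | (2E,7S)-8-hydroxy-3,7-dimethyloct-2-en-1-yl acetate | OC[C@@H](C)CCC/C(C)=C/COC(C)=O | intermediate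
8 | alkenylalane, dimethyl[(1E)-5-(dimethylaluminiooxy)-5-(furan-3-yl)-2-methylpent-1-en-1-yl]aluminium | C[Al](C)/C=C(\C)CCC(O[Al](C)C)c1ccoc1 | intermediate
9 | (2S,6E,9E)-13-(furan-3-yl)-2,6,10-trimethyltrideca-6,9-diene-1,13-diol (both C13 epimers) | OC[C@@H](C)CCC/C(C)=C/C/C=C(\C)CCC(O)c1ccoc1 | intermediate
10 | (2S,6E,9E)-13-(furan-3-yl)-2,6,10-trimethyl-13-oxotrideca-6,9-dienal | O=C[C@@H](C)CCC/C(C)=C/C/C=C(\C)CCC(=O)c1ccoc1 | intermediate
11 | (4E,7E,12S)-1-(furan-3-yl)-4,8,12-trimethyltetradeca-4,7-dien-13-yn-1-one | C#C[C@@H](C)CCC/C(C)=C/C/C=C(\C)CCC(=O)c1ccoc1 | intermediate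
12 | (4E,7E,12S)-1-(furan-3-yl)-4,8,12-trimethylheptadeca-4,7-dien-13-yne-1,15-dione | CCC(=O)C#C[C@@H](C)CCC/C(C)=C/C/C=C(\C)CCC(=O)c1ccoc1 | intermediate
13 | (4E,7E,12S,13E)-1-(furan-3-yl)-4,8,12-trimethyl-14-(tributylstannyl)heptadeca-4,7,13-triene-1,15-dione | CCC(=O)/C(=C\[C@@H](C)CCC/C(C)=C/C/C=C(\C)CCC(=O)c1ccoc1)[Sn](CCCC)(CCCC)CCCC | intermediate
14 | (4E,7E,12S,13E)-1-(furan-3-yl)-14-iodo-4,8,12-trimethylheptadeca-4,7,13-triene-1,15-dione | CCC(=O)/C(I)=C\[C@@H](C)CCC/C(C)=C/C/C=C(\C)CCC(=O)c1ccoc1 | intermediate
15 | β-keto carboxylate (14 carboxylated at C3, as its DBU-H+ salt; C3 epimers) | CC(C(=O)[O-])C(=O)/C(I)=C\[C@@H](C)CCC/C(C)=C/C/C=C(\C)CCC(=O)c1ccoc1.C1CCC2=[NH+]CCCN2CC1 | intermediate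
16 | (5E)-5-[(2S,6E,9E)-13-(furan-3-yl)-2,6,10-trimethyl-13-oxotrideca-6,9-dien-1-ylidene]-4-hydroxy-3-methylfuran-2(5H)-one | CC1=C(O)/C(=C\[C@@H](C)CCC/C(C)=C/C/C=C(\C)CCC(=O)c2ccoc2)OC1=O | target

Total step count: 9. Longest linear sequence: 8 steps (steps 2 to 9, from geranyl acetate).

Steps most likely to fail

Step 9 (proposed new method). The vinylic C–I bond may fail to engage the copper carboxylate before the β-keto carboxylate loses CO2 again. The carboxylate may instead close in the 6-endo oxa-Michael sense, or the iodide may lose its geometry by reversible conjugate addition of base or iodide. The fallback uses known chemistry and sets out from ynone 12. Silver-catalysed CO2 incorporation (AgOAc 10 mol %, DBU, CO2 1.0 MPa, MeCN, rt; enolate carboxylation, then 5-exo-dig anti-oxyargentation and protodemetalation) should give the (5Z)-isomer of the target F1. Visible-light triplet-sensitised E/Z isomerisation of the ylidene butenolide chromophore (Ir(ppy)3 1 mol %, blue LED, MeCN), which is not expected to excite the isolated trisubstituted alkenes, should then give a photostationary mixture. Compound 16 is separated from it by HPLC and F1 is recycled, so the fallback returns at 16 at the price of a separation.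

Step 4. The palladium-catalysed allylation of the alkoxide-bearing alkenylalane by the allylic acetate may be slower than protodealumination, or may proceed with scrambling of regiochemistry and alkene geometry at the π-allyl stage. The fallback sets out from alkyne 4. The same carboalumination is quenched with I2 to give the isolable (4E)-1-(furan-3-yl)-5-iodo-4-methylpent-4-en-1-ol F2. Miyaura borylation (B2pin2, PdCl2(PPh3)2, PPh3, KOPh, toluene, 50 °C) should give (4E)-1-(furan-3-yl)-4-methyl-5-(4,4,5,5-tetramethyl-1,3,2-dioxaborolan-2-yl)pent-4-en-1-ol F3. Suzuki–Miyaura allylation of F3 with acetate 7 (Pd(PPh3)4, K2CO3, THF/H2O, 50 °C) then forms the same alkenyl–allyl bond without any aluminium reagent and returns to the route at diol 9.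

Step 3. Enantiofacial discrimination on a 2-methylallylic alcohol may be insufficient, or the sense of induction may differ from the assumed one. The fallback sets out from 6 and moves the hydrogenation to the tiglic-acid substrate class, for which the sense and level of induction of Ru-BINAP dicarboxylates are established. MnO2 (CH2Cl2, rt) should give (2E,6E)-3,7-dimethyl-8-oxoocta-2,6-dien-1-yl acetate F4. Pinnick oxidation (NaClO2, NaH2PO4, 2-methylbut-2-ene, t-BuOH/H2O) should give (2E,6E)-8-acetoxy-2,6-dimethylocta-2,6-dienoic acid F5. Hydrogenation with Ru(OAc)2[(S)-BINAP] (H2 4 atm, MeOH, ligand chosen by analogy with tiglic acid) should give (2S,6E)-8-acetoxy-2,6-dimethyloct-6-enoic acid F6. Reduction through the mixed carbonic anhydride (i-BuOCOCl, N-methylmorpholine, THF, −10 °C; then NaBH4, H2O), which spares the acetate and the alkene, returns to the route at 7.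

Further compounds
F1 | step 9 | (5Z)-5-[(2S,6E,9E)-13-(furan-3-yl)-2,6,10-trimethyl-13-oxotrideca-6,9-dien-1-ylidene]-4-hydroxy-3-methylfuran-2(5H)-one | CC1=C(O)/C(=C/[C@@H](C)CCC/C(C)=C/C/C=C(\C)CCC(=O)c2ccoc2)OC1=O
F2 | step 4 | (4E)-1-(furan-3-yl)-5-iodo-4-methylpent-4-en-1-ol (racemic) | I/C=C(\C)CCC(O)c1ccoc1
F3 | step 4 | (4E)-1-(furan-3-yl)-4-methyl-5-(4,4,5,5-tetramethyl-1,3,2-dioxaborolan-2-yl)pent-4-en-1-ol (racemic) | CC1(C)OB(/C=C(\C)CCC(O)c2ccoc2)OC1(C)C
F4 | step 3 | (2E,6E)-3,7-dimethyl-8-oxoocta-2,6-dien-1-yl acetate | O=C/C(C)=C/CC/C(C)=C/COC(C)=O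
F5 | step 3 | (2E,6E)-8-acetoxy-2,6-dimethylocta-2,6-dienoic acid | OC(=O)/C(C)=C/CC/C(C)=C/COC(C)=O
F6 | step 3 | (2S,6E)-8-acetoxy-2,6-dimethyloct-6-enoic acid | OC(=O)[C@@H](C)CCC/C(C)=C/COC(C)=O
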